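**Strategy.** Numbering follows 1-benzoxepine (O1, C2–C5, C5a, C6–C9, C9a). The route rests on cutting the oxepene ring at C4–C5 and at the ring-fusion bond C5a–C9a, which also opens the cyclohexane. One iron-hydride-initiated radical bicyclisation re-forms both: hydrogen-atom transfer to a 1-alken-2-yl ester makes the C9a methyl group and a tertiary α-acyloxy radical, which closes the cyclohexane onto a vinyl group (C9a–C5a); the new primary radical closes a seven-membered lactone at the β-carbon of a sulfonyl methacrylate (C5–C4) and expels the sulfonyl radical, restoring C3=C4. It exploits the oxygen- and methyl-bearing ring-fusion carbon C9a beside the C5a–C5 unit and the C3=C4 alkene adjoining C2. The precursor is an acyclic enol ester carrying the C7 bromide; C2 enters as a lactone carbonyl.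

Key step: step 7

Remark on the chemistry: the (2S,5S) antipode of 2,5-diphenylpyrrolidine is assumed to deliver the (R)-α-bromoaldehyde in step 2; if the sense of induction is the opposite, the (2R,5R) catalyst is used instead.

**Step 1**
Reactants: 1 methyl 3,3-dimethylpent-4-enoate
Product: 2 3,3-dimethylpent-4-enal
Conditions: DIBAL-H (1.05 equiv), CH2Cl2, −78 °C; aqueous Rochelle salt
Reagents that add atoms: none
Why: Partial ester reduction: at −78 °C the tetrahedral aluminium hemiacetal is stable and should release the aldehyde only on work-up.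

**Step 2**
Reactants: 2 3,3-dimethylpent-4-enal
Product: 4 (2R)-2-bromo-3,3-dimethylpent-4-en-1-ol, via (2R)-2-bromo-3,3-dimethylpent-4-enal 3 (not isolated)
Conditions: (2S,5S)-2,5-diphenylpyrrolidine (20 mol%), PhCO2H (20 mol%), 4,4-dibromo-2,6-di-tert-butylcyclohexa-2,5-dien-1-one, CH2Cl2/pentane, −24 °C; then NaBH4, MeOH, 0 °C
Reagents that add atoms: 4,4-dibromo-2,6-di-tert-butylcyclohexa-2,5-dien-1-one, O=C1C(C(C)(C)C)=CC(Br)(Br)C=C1C(C)(C)C
Why: Organocatalytic asymmetric α-bromination of an aldehyde: the C2-symmetric amine forms an enamine with one face shielded, bromine transfer sets the C–Br stereocentre (the later C7), and in-situ borohydride reduction fixes the labile α-bromoaldehyde as the bromohydrin.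

**Step 3**
Reactants: 4 (2R)-2-bromo-3,3-dimethylpent-4-en-1-ol
Product: 5 (2R)-2-bromo-3,3-dimethylpent-4-en-1-yl trifluoromethanesulfonate
Conditions: Tf2O, 2,6-lutidine, CH2Cl2, −78 °C; used crude
Reagents that add atoms: trifluoromethanesulfonic anhydride, O=S(=O)(OS(=O)(=O)C(F)(F)F)C(F)(F)F
Why: O-Sulfonylation of the primary alcohol with a hindered pyridine base at low temperature should leave the neighbouring C–Br centre untouched.

**Step 4**
Reactants: 5 (2R)-2-bromo-3,3-dimethylpent-4-en-1-yl trifluoromethanesulfonate; 6 1-(trimethylsilyl)propyne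
Product: 8 (4S)-4-bromo-3,3-dimethyloct-1-en-7-yne, via trimethylsilyl alkyne 7 (not isolated)
Conditions: 6, n-BuLi, THF, −78 °C; then 5, THF/DMPU, −78 °C; then K2CO3 (cat.), MeOH, rt
Reagents that add atoms: none
Why: SN2 alkylation of the propargylic lithium reagent at the primary triflate (the secondary bromide is a spectator, and its descriptor changes only by priority), followed by methanolysis of the C–Si bond.

**Step 5**
Reactants: 9 (E)-3-bromo-2-methylacrylic acid
Product: 10 (E)-2-methyl-3-(phenylsulfonyl)acrylic acid
Conditions: PhSO2Na (1.5 equiv), DMF, 80 °C; aqueous HCl work-up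
Reagents that add atoms: sodium benzenesulfinate, [Na+].[O-]S(=O)c1ccccc1
Why: Vinylic substitution by addition–elimination of sulfinate at the β-carbon of the β-bromoacrylic acid should give the E vinyl sulfone.

**Step 6**
Reactants: 8 (4S)-4-bromo-3,3-dimethyloct-1-en-7-yne; 10 (E)-2-methyl-3-(phenylsulfonyl)acrylic acid
Product: 11 (5S)-5-bromo-6,6-dimethylocta-1,7-dien-2-yl (E)-2-methyl-3-(phenylsulfonyl)prop-2-enoate
Conditions: [RuCl2(p-cymene)]2 (1 mol%), P(2-furyl)3 (2 mol%), Na2CO3 (4 mol%), toluene, 50 °C
Reagents that add atoms: none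
Why: Ruthenium-catalysed Markovnikov addition of a carboxylic acid to a terminal alkyne should give the 1-alken-2-yl ester regiospecifically under near-neutral conditions that spare the bromide, the vinyl group and the vinyl sulfone.

**Step 7**
Reactants: 11 (5S)-5-bromo-6,6-dimethylocta-1,7-dien-2-yl (E)-2-methyl-3-(phenylsulfonyl)prop-2-enoate
Product: 12 (5aS,7S,9aS)-7-bromo-3,6,6,9a-tetramethyl-5a,6,7,8,9,9a-hexahydro-1-benzoxepin-2(5H)-one
Conditions: Fe(acac)3 (0.5 equiv), PhSiH2(Oi-Pr) (3 equiv), i-PrOH, 60 °C, slow addition of 11 to a final 0.002 M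
Reagents that add atoms: none
Why: Proposed new method: an iron hydride made from Fe(acac)3 and the silane transfers a hydrogen atom to the terminal CH2 of the electron-rich 1-alken-2-yl ester (closest known type: hydrogen-atom-transfer-initiated reductive coupling and cyclisation of heteroatom-substituted donor olefins onto acceptor olefins), which makes the C9a methyl group and a tertiary α-acyloxy radical at C9a. This radical closes the cyclohexane by 6-exo-trig attack on the internal carbon of the vinyl group (C9a–C5a) through a chair transition state, and the primary radical at C5 then closes the lactone by 7-endo-trig Giese addition to the sulfonyl-bearing β-carbon C4 of the methacrylate (C5–C4). β-Scission of the benzenesulfonyl radical, as in radical alkenylations with vinyl sulfones, restores C3=C4 (necessarily Z in the ring), and the sulfonyl radical returns divalent iron to trivalent iron. C5a is set by the chair with the C7 bromide and the new CH2 arm both equatorial; C9a is set by the acyloxy group lying anti to the alkene (pseudo-equatorial) with the methyl group cis to the new CH2, the sense known for 6-exo ketyl–olefin closures and for 1-alkyl-substituted alkenyl radicals. The step needs hydrogen-atom transfer to the 1,1-disubstituted enol ester rather than to the monosubstituted vinyl group or the electron-poor acrylate, 6-exo rather than 7-endo first closure, and attack at C4 rather than C3; the donor character of the enol ester, the chain length, and the fully substituted C3 next to the ester (which makes C4 the electrophilic, unhindered terminus) should secure these. High dilution and the polar protic solvent should favour the s-cis ester rotamer needed for the seven-membered closure over bimolecular trapping.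

**Step 8**
Reactants: 12 (5aS,7S,9aS)-7-bromo-3,6,6,9a-tetramethyl-5a,6,7,8,9,9a-hexahydro-1-benzoxepin-2(5H)-one
Product: 13 (5aS,7S,9aS)-7-bromo-2-(bromomethyl)-3,6,6,9a-tetramethyl-2,5,5a,6,7,8,9,9a-octahydro-1-benzoxepin-2-ol (mixture of C2 epimers)
Conditions: CH2Br2 (3 equiv), MeLi·LiBr (2.5 equiv, added last), THF/Et2O, −78 °C; AcOH quench at −78 °C
Reagents that add atoms: dibromomethane, BrCBr
Why: Bromomethyllithium, made in situ by bromine–lithium exchange, should add 1,2 to the lactone carbonyl to give a tetrahedral alkoxide that is stable at −78 °C and is protonated cold to the bromomethyl lactol (carbenoid homologation of esters and lactones to halomethyl ketone equivalents).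

**Step 9**
Reactants: 13 (5aS,7S,9aS)-7-bromo-2-(bromomethyl)-3,6,6,9a-tetramethyl-2,5,5a,6,7,8,9,9a-octahydro-1-benzoxepin-2-ol
Product: 14 palisadin B, (2R,5aS,7S,9aS)-7-bromo-2-(bromomethyl)-3,6,6,9a-tetramethyl-2,5,5a,6,7,8,9,9a-octahydro-1-benzoxepine
Conditions: Et3SiH (5 equiv), BF3·OEt2 (2 equiv), CH2Cl2, −78 to −20 °C
Reagents that add atoms: none
Why: Reductive etherification of a lactol: Lewis-acid ionisation gives the alkene-conjugated cyclic oxocarbenium ion, which the silane should reduce at C2 from the face opposite the pseudo-axial C9a methyl group, placing H anti and CH2Br syn to that methyl (2R).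

**Compound list**
1 | methyl 3,3-dimethylpent-4-enoate | COC(=O)CC(C)(C)C=C | starting material
2 | 3,3-dimethylpent-4-enal | O=CCC(C)(C)C=C | intermediate
3 | (2R)-2-bromo-3,3-dimethylpent-4-enal | C=CC(C)(C)[C@@H](Br)C=O | intermediate
4 | (2R)-2-bromo-3,3-dimethylpent-4-en-1-ol | C=CC(C)(C)[C@@H](Br)CO | intermediate
5 | (2R)-2-bromo-3,3-dimethylpent-4-en-1-yl trifluoromethanesulfonate | C=CC(C)(C)[C@@H](Br)COS(=O)(=O)C(F)(F)F | intermediate
6 | 1-(trimethylsilyl)propyne | CC#C[Si](C)(C)C | starting material
7 | [(5S)-5-bromo-6,6-dimethyloct-7-en-1-yn-1-yl]trimethylsilane | C=CC(C)(C)[C@@H](Br)CCC#C[Si](C)(C)C | intermediate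
8 | (4S)-4-bromo-3,3-dimethyloct-1-en-7-yne | C=CC(C)(C)[C@@H](Br)CCC#C | intermediate
9 | (E)-3-bromo-2-methylacrylic acid | OC(=O)/C(C)=C/Br | starting material
10 | (E)-2-methyl-3-(phenylsulfonyl)acrylic acid | OC(=O)/C(C)=C/S(=O)(=O)c1ccccc1 | intermediate
11 | (5S)-5-bromo-6,6-dimethylocta-1,7-dien-2-yl (E)-2-methyl-3-(phenylsulfonyl)prop-2-enoate | C=CC(C)(C)[C@@H](Br)CCC(=C)OC(=O)/C(C)=C/S(=O)(=O)c1ccccc1 | intermediate
12 | (5aS,7S,9aS)-7-bromo-3,6,6,9a-tetramethyl-5a,6,7,8,9,9a-hexahydro-1-benzoxepin-2(5H)-one | CC1=CC[C@H]2C(C)(C)[C@@H](Br)CC[C@]2(C)OC1=O | intermediate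
13 | (5aS,7S,9aS)-7-bromo-2-(bromomethyl)-3,6,6,9a-tetramethyl-2,5,5a,6,7,8,9,9a-octahydro-1-benzoxepin-2-ol | CC1=CC[C@H]2C(C)(C)[C@@H](Br)CC[C@]2(C)OC1(O)CBr | intermediate
14 | palisadin B, (2R,5aS,7S,9aS)-7-bromo-2-(bromomethyl)-3,6,6,9a-tetramethyl-2,5,5a,6,7,8,9,9a-octahydro-1-benzoxepine | CC1=CC[C@H]2C(C)(C)[C@@H](Br)CC[C@]2(C)O[C@H]1CBr | target

**Total step count:** 9
**Longest linear sequence:** 8 steps (steps 1, 2, 3, 4, 6, 7, 8, 9)

**Steps most likely to fail**

1. Step 7 (Proposed new method). What may go wrong as a process: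
   - The primary radical formed after the first ring closure may be reduced or trapped bimolecularly before the slow 7-endo closure, which needs the disfavoured s-cis ester rotamer.
   - Facial selectivity at C9a in the 6-exo closure may be low or reversed, because the methyl group must end up axial beside the axial C6 methyl.
   - Hydrogen-atom transfer may also reach the vinyl group.

   Fallback with known chemistry, setting out from 8 and returning at 12; the two bonds are made in separate two-electron steps. Palladium-catalysed borylative cyclisation of the 1,7-enyne (Pd(OAc)2, B2pin2, MeOH, toluene, 50 °C) should close C5a–C9a and give 2-{[(1R,3S)-3-bromo-2,2-dimethyl-6-methylidenecyclohexyl]methyl}-4,4,5,5-tetramethyl-1,3,2-dioxaborolane F1, with the bromide cis to the boronate arm. Suzuki coupling with methyl (Z)-3-iodo-2-methylacrylate (PdCl2(dppf), Ag2O, K2CO3, THF, 60 °C) should form C5–C4 and give methyl (2Z)-4-[(1R,3S)-3-bromo-2,2-dimethyl-6-methylidenecyclohexyl]-2-methylbut-2-enoate F2. LiOH in THF/water should give (2Z)-4-[(1R,3S)-3-bromo-2,2-dimethyl-6-methylidenecyclohexyl]-2-methylbut-2-enoic acid F3. Cobalt-hydride Markovnikov hydroacyloxylation of the methylidene group (Co(salen) complex Co(C16H14N2O2), N-fluoro-2,4,6-trimethylpyridinium tetrafluoroborate, (Me2SiH)2O, PhCF3, 0 °C) should then close lactone 12, the carboxyl group attacking C9a from the equatorial side, away from the axial C6 methyl.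

2. Step 4. What may go wrong as a process: the basic lithium reagent may eliminate triflic acid from the β-bromo triflate instead of substituting it, or neighbouring-bromine participation may move the bromide.

   Fallback setting out from 3 and returning at 8; the chain is built by olefination instead of alkylation. The crude aldehyde 3 is not reduced but treated with Ph3P=CHCO2Et (CH2Cl2, 0 °C), which should give ethyl (2E,4S)-4-bromo-5,5-dimethylhepta-2,6-dienoate F4. Copper-hydride conjugate reduction ([(Ph3P)CuH]6 cat., polymethylhydrosiloxane, t-BuOH, toluene) should give ethyl (4S)-4-bromo-5,5-dimethylhept-6-enoate F5. DIBAL-H at −78 °C should give (4S)-4-bromo-5,5-dimethylhept-6-enal F6. Seyferth–Gilbert homologation with dimethyl (1-diazo-2-oxopropyl)phosphonate (K2CO3, MeOH) should give alkyne 8.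

3. Step 9. What may go wrong as a process: hydride may be delivered to C4 (conjugate reduction to a cyclic enol ether) or to the wrong face of the oxocarbenium ion, or ionisation next to the electron-withdrawing CH2Br group may be so slow that the lactol opens to the hydroxy enone.

   Fallback setting out from 12 and returning at 14; C2 is built by methylenation and hydroboration instead of carbenoid addition and ionic reduction. Petasis methylenation of 12 (Cp2TiMe2, toluene, 70 °C) should give (5aS,7S,9aS)-7-bromo-3,6,6,9a-tetramethyl-2-methylidene-2,5,5a,6,7,8,9,9a-octahydro-1-benzoxepine F7. Hydroboration with 9-BBN from the face opposite the C9a methyl group, then NaBO3, should give [(2R,5aS,7S,9aS)-7-bromo-3,6,6,9a-tetramethyl-2,5,5a,6,7,8,9,9a-octahydro-1-benzoxepin-2-yl]methanol F8. An Appel reaction (CBr4, PPh3, CH2Cl2, 0 °C) should give 14.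

**Further compounds**
F1 | step 7 | 2-{[(1R,3S)-3-bromo-2,2-dimethyl-6-methylidenecyclohexyl]methyl}-4,4,5,5-tetramethyl-1,3,2-dioxaborolane | C=C1CC[C@H](Br)C(C)(C)[C@@H]1CB1OC(C)(C)C(C)(C)O1
F2 | step 7 | methyl (2Z)-4-[(1R,3S)-3-bromo-2,2-dimethyl-6-methylidenecyclohexyl]-2-methylbut-2-enoate | C=C1CC[C@H](Br)C(C)(C)[C@@H]1C/C=C(/C)C(=O)OC
F3 | step 7 | (2Z)-4-[(1R,3S)-3-bromo-2,2-dimethyl-6-methylidenecyclohexyl]-2-methylbut-2-enoic acid | C=C1CC[C@H](Br)C(C)(C)[C@@H]1C/C=C(/C)C(=O)O
F4 | step 4 | ethyl (2E,4S)-4-bromo-5,5-dimethylhepta-2,6-dienoate | C=CC(C)(C)[C@@H](Br)/C=C/C(=O)OCC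
F5 | step 4 | ethyl (4S)-4-bromo-5,5-dimethylhept-6-enoate | C=CC(C)(C)[C@@H](Br)CCC(=O)OCC
F6 | step 4 | (4S)-4-bromo-5,5-dimethylhept-6-enal | C=CC(C)(C)[C@@H](Br)CCC=O
F7 | step 9 | (5aS,7S,9aS)-7-bromo-3,6,6,9a-tetramethyl-2-methylidene-2,5,5a,6,7,8,9,9a-octahydro-1-benzoxepine | CC1=CC[C@H]2C(C)(C)[C@@H](Br)CC[C@]2(C)OC1=C
F8 | step 9 | [(2R,5aS,7S,9aS)-7-bromo-3,6,6,9a-tetramethyl-2,5,5a,6,7,8,9,9a-octahydro-1-benzoxepin-2-yl]methanol | CC1=CC[C@H]2C(C)(C)[C@@H](Br)CC[C@]2(C)O[C@H]1CO
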